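## Structural features

The target 23 is a 1-aryl-1,2-dihydronaphthalene. Ring A (C4a, C5–C8, C8a) is aromatic and carries methoxy groups at C6 and C8 and a free hydroxyl at C7. Ring B (C1–C4) contains one double bond, C3=C4, conjugated with ring A. C1 bears a 4-hydroxy-3,5-dimethoxyphenyl group (ring C), and C2 and C3 each bear a methyl group. The two stereocentres C1 and C2 are adjacent, both (S), with the C1 aryl group and the C2 methyl group cis. C1 is doubly benzylic and sits next to the C8 methoxy group, which should push its aryl substituent into a pseudoaxial position. The fragile parts are the two hindered, easily oxidised 2,6-dimethoxyphenols and the electron-rich styrene C3=C4, which can migrate towards C1=C2 under acid or aromatise under oxidants, in both cases with loss of the stereocentres. The real difficulty is the absolute configuration at C1, a CH that carries two almost identical trioxygenated aryl groups, together with the cis methyl group at C2. The key step uses the fact that C2 and its methyl carbon can be the two carbons of a terminal alkyne on C1, while C4, C3 and the C3 methyl are the carbonyl, α-carbon and β-carbon of a propiophenone on ring A. A gold-activated alkyne and a silyl enol ether then join C2 to C3 and close ring B.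

## Logic of the disconnections

23 to 22. The C3=C4 double bond is traced back to a C4–OH and a C3–H bond. C4 is benzylic and para to the free C7 hydroxyl, so loss of water needs only a trace of weak acid and the styrene appears in the last step. The forward step must lose the proton from C3 only, which is the only position that restores ring A, and must not be acidic enough to move the double bond towards C1.

22 to 21 to 20. The C4–H bond goes back to a ketone and both phenolic O–H bonds go back to benzyl ethers. The benzyl groups are removed by hydrogenolysis while ring B is still saturated, so no Lewis acid has to be used on the finished dihydronaphthalene. The demand is that hydrogenolysis spares the aryl ketone and that hydride reduction works in the presence of free phenols.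

20 to 19. The C2–H bond and one C–H bond of the C2 methyl group are removed, which turns the C2 stereocentre into an exocyclic C2 methylene. This leaves C1 as the only stereocentre of consequence in 19. The forward hydrogenation must come from the face opposite the C1 aryl group.

19 to 18. The C2–C3 bond is cut. This is the ring B bond whose formation does not touch C1 and whose two ends are an alkyne carbon and an enol ether carbon. Ring B opens to a diarylpropyne carrying a propiophenone enol ether. The forward step needs 6-exo closure and non-basic conditions so that the propargylic C1–H is preserved.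

18 to 17 to 16. The O–Si bond of the enol ether and then the C4=O group are traced back to a ketone and its cyclic ketal. The ketal is needed for the fragment coupling further back. The forward enolisation must avoid strong base, because both the alkyne C–H and the doubly benzylic C1–H are acidic.

16 to 15 to 14 to 13 and 12. The C1–C(sp) bond is cut after the ring C benzyl ether and the alkyne silyl group have been traced back. In 13, C1 is a trigonal carbon at the end of a cross-conjugated dienone, so the C1 stereocentre reduces to a face selection by a chiral catalyst during addition of 12. 13 itself comes from 11 by loss of a silyl group from the ring C oxygen and of acetate from C1. The demand is enantioface discrimination at a carbon that carries a di-ortho-substituted aryl group.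

11 to 7 and 8. The C1–C8a bond is cut into the aryl anion 9 at C8a and the formyl carbon of 8. Both halves derive from 1, which makes the plan convergent. The C4 carbonyl must be masked as the ketal of 7, so that 9 cannot attack it and the C1 oxygen of 10 cannot close onto it. 10 is acetylated in the flask to provide the leaving group that step 8 needs.

7 to 6 to 5 to 3 and 4; 3 to 2 to 1; 8 to 1. The ketal, the C4 oxidation level and the C3–C4 bond are traced back to addition of 4 to the formyl group of 3. The C8a–Br bond and the benzyl ether lead back to 1, and a single silylation links 8 to 1. The two free ring positions of 2 are equivalent, so the bromination has no regiochemical issue.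

## Other disconnections considered

Alternative 1: The cut is at the C1–ring C bond and the C2–CH3 bond, across the C1=C2 double bond of the (E)-alkenyl pinacolboronate A2 (ring A with its C4 carbon as a dimethyl acetal). In the forward step MeLi would convert A2 into its ate complex. An arylpalladium triflate (divalent palladium), formed from the aryl triflate A3 with Pd(OAc)2 and a chiral bisphosphine, would then bind the alkene and trigger the 1,2-shift of methyl from boron to C2 while the aryl group is delivered to C1, giving A1.
- In its favour: C1 and C2 would both be set in one catalyst-controlled, stereospecific addition across an alkene of defined geometry. No quinone methide is needed, and no substrate-controlled hydrogenation.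
- Against it: β-aryl alkenylboronates are the difficult substrates for this coupling because direct cross-coupling at boron competes. The aryl group here is di-ortho-substituted. Methyl is one of the less willing migrating groups in 1,2-metallate shifts.
- Against it: the key step closes no ring. The C2–B bond of A1 would still have to become the C2–C3 bond (for example isopropenylation at boron), the acetal a styrene, and ring B would be closed by metathesis before debenzylation.
- Comparison: on stereocontrol this plan is the better one in principle, since both centres come from one event and no epimer mixture at C3 arises. On ring construction the chosen plan is better, since its key step closes ring B. Step economy is estimated as about equal. Both key steps rest on activation of a π bond by a late transition metal, but the gold step has closer precedent for its exact bond type.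

Alternative 2: The cuts are at C1–C2 and C3–C4, a retro-Diels–Alder opening of ring B. In the forward step, irradiation of the 2-benzylbenzaldehyde A5 near 350 nm would give the (E)-hydroxy-o-quinodimethane by 1,5-hydrogen shift. This would add endo to the chiral butenolide A6, anti to its menthyloxy group, to give the cycloadduct A4.
- In its favour: ring B and four contiguous stereocentres, including C1 and C2 in the cis relationship, would form in one reagent-free step from an achiral, short precursor. The auxiliary is inexpensive. Photoenol cycloadditions of this kind have close precedent in aryltetralin lignan construction.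
- Against it: the two lactone carbons arrive at the acetal and carboxyl oxidation levels and both must be reduced to methyl groups, with the C4 hydroxyl kept apart for the final dehydration. That is estimated at five to six operations after the cycloaddition.
- Against it: the auxiliary is stoichiometric, and the C8 methoxy group next to the benzylic carbon may speed reketonisation of the photoenol.
- Comparison: per key step this plan builds more (two bonds, one ring, four centres against one bond, one ring, no centre), and on that point it is the better one. On redox economy the chosen plan is better, because its alkyne and ketone carbons are already at or next to the final oxidation levels. The total lengths are estimated to be similar.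

Alternative 3: The cut is at C1–C2 only. In the forward step the hydrazone A8, with a (Z)-2-methylbut-1-enyl group ortho to the diaryl hydrazone carbon, would be oxidised by MnO2 to the diaryldiazomethane. Rh2(S-PTAD)4 would generate the donor/donor carbene at C1, which would insert into the allylic C2–H bond of the ethyl group to give A7.
- In its favour: the precursor is achiral and short to make. The catalyst would set C1 and C2 together. Only debenzylation would remain, so no redox adjustment and no C3 epimer mixture arise. On step economy this is the best of the four plans.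
- Against it: ring closure by C–H insertion to a six-membered carbocycle is less favourable than the five-membered mode. The carbene is ortho to an alkene and may add to the C3=C4 bond or cyclise to an indene instead.
- Against it: the (Z) geometry of the trisubstituted alkene in A8 must be secured, and hydrazone formation on a tri-ortho-substituted benzophenone is demanding. Cis selectivity and enantioselectivity for this ring size are open.
- Comparison: structurally it is the most direct, but its key step is the most speculative. The chosen plan spends more steps but relies on a ring closure with direct precedent and on a hydrogenation whose face selectivity follows from the ring conformation.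

Key step: step 12

Remark (assumption on the chemistry): the sense of induction of the copper/pybox catalyst in step 8 cannot be derived from first principles, so it is to be established in a test run and the enantiomer of the ligand chosen accordingly; atom labels C1–C8a are those of the dihydronaphthalene core of 23 and are used for all intermediates.

## Route

Step 1
Reactants: 1 syringaldehyde (4-hydroxy-3,5-dimethoxybenzaldehyde)
Product: 2 4-(benzyloxy)-3,5-dimethoxybenzaldehyde
Conditions: BnBr, K2CO3, DMF, 60 °C
Reagents that add atoms: benzyl bromide, BrCc1ccccc1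
Why: Williamson etherification of the phenoxide; the benzyl ether should survive organolithium, fluoride, aqueous acid, gold and iridium chemistry and can be removed by hydrogenolysis once ring B is saturated.

Step 2
Reactants: 2 4-(benzyloxy)-3,5-dimethoxybenzaldehyde
Product: 3 4-(benzyloxy)-2-bromo-3,5-dimethoxybenzaldehyde
Conditions: NBS, MeCN, rt, dark
Reagents that add atoms: N-bromosuccinimide, O=C1CCC(=O)N1Br
Why: Electrophilic aromatic bromination; the two free ring positions are equivalent and activated by the methoxy groups, so only one monobromide can form, and the formyl group and the first bromine slow a second substitution.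

Step 3
Reactants: 3 4-(benzyloxy)-2-bromo-3,5-dimethoxybenzaldehyde; 4 ethylmagnesium bromide
Product: 5 rac-1-[4-(benzyloxy)-2-bromo-3,5-dimethoxyphenyl]propan-1-ol
Conditions: THF, −20 to 0 °C; aq. work-up
Reagents that add atoms: none
Why: Grignard 1,2-addition to the aldehyde brings in C3 and its methyl carbon; magnesium–bromine exchange at the aryl bromide is much slower at this temperature, and the racemic carbinol centre is removed in step 4.

Step 4
Reactants: 5 rac-1-[4-(benzyloxy)-2-bromo-3,5-dimethoxyphenyl]propan-1-ol
Product: 6 1-[4-(benzyloxy)-2-bromo-3,5-dimethoxyphenyl]propan-1-one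
Conditions: Dess–Martin periodinane, CH2Cl2, rt
Reagents that add atoms: none
Why: Dess–Martin oxidation of a secondary benzylic alcohol under neutral conditions; no other oxidisable group is present.

Step 5
Reactants: 6 1-[4-(benzyloxy)-2-bromo-3,5-dimethoxyphenyl]propan-1-one
Product: 7 2-[4-(benzyloxy)-2-bromo-3,5-dimethoxyphenyl]-2-ethyl-1,3-dioxolane
Conditions: ethylene glycol, p-TsOH·H2O (cat.), toluene, reflux, Dean–Stark
Reagents that add atoms: ethylene glycol, OCCO
Why: Acid-catalysed ketalisation with azeotropic removal of water; the ketal keeps the aryllithium of step 7 from attacking its own carbonyl and keeps the C1 oxygen and the later quinone methide from closing onto a ketone oxygen.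

Step 6
Reactants: 1 syringaldehyde (4-hydroxy-3,5-dimethoxybenzaldehyde)
Product: 8 4-[(tert-butyldimethylsilyl)oxy]-3,5-dimethoxybenzaldehyde
Conditions: TBSCl, imidazole, DMF, rt
Reagents that add atoms: tert-butyldimethylsilyl chloride, CC(C)(C)[Si](C)(C)Cl
Why: Silylation of the phenol; the aryl silyl ether tolerates the aryllithium and later serves as the fluoride-sensitive trigger for quinone methide formation.

Step 7
Reactants: 7 2-[4-(benzyloxy)-2-bromo-3,5-dimethoxyphenyl]-2-ethyl-1,3-dioxolane; 8 4-[(tert-butyldimethylsilyl)oxy]-3,5-dimethoxybenzaldehyde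
Product: 11 rac-[3-(benzyloxy)-6-(2-ethyl-1,3-dioxolan-2-yl)-2,4-dimethoxyphenyl]{4-[(tert-butyldimethylsilyl)oxy]-3,5-dimethoxyphenyl}methyl acetate, via aryllithium 9 (not isolated), via lithium alkoxide 10 (not isolated)
Conditions: n-BuLi, THF, −78 °C; 8, −78 °C; Ac2O, −78 to 0 °C
Reagents that add atoms: acetic anhydride, CC(=O)OC(C)=O
Why: Bromine–lithium exchange is faster than any deprotonation at −78 °C, and addition of 9 to the aldehyde forms the C1–C8a bond. Acetylation of 10 in the flask turns the C1 oxygen into a leaving group; the racemic C1 centre becomes trigonal in step 8.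

Step 8
Reactants: 11 rac-[3-(benzyloxy)-6-(2-ethyl-1,3-dioxolan-2-yl)-2,4-dimethoxyphenyl]{4-[(tert-butyldimethylsilyl)oxy]-3,5-dimethoxyphenyl}methyl acetate; 12 trimethylsilylacetylene
Product: 14 4-{(1S)-1-[3-(benzyloxy)-6-(2-ethyl-1,3-dioxolan-2-yl)-2,4-dimethoxyphenyl]-3-(trimethylsilyl)prop-2-yn-1-yl}-2,6-dimethoxyphenol, via quinone methide 13 (not isolated)
Conditions: TBAF (1.0 equiv), THF, −40 °C; then added slowly to (CuOTf)2·C6H6 (5 mol%), Ph-pybox (12 mol%, as a single enantiomer selected to give (1S)-14), 12, i-Pr2NEt, toluene, −20 °C
Reagents that add atoms: none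
Why: Proposed new method: fluoride frees the ring C phenoxide, which expels acetate to give 13, and a pybox-bound monovalent copper acetylide formed from 12 and the amine adds to the exocyclic carbon in the 1,6 sense, driven by re-aromatisation of ring C; the closest known reaction types are the copper-catalysed enantioselective additions of terminal alkynes to iminium and cyclic oxocarbenium ions and the catalytic enantioselective 1,6-additions of other nucleophiles to δ-aryl p-quinone methides. The C1 stereocentre is set here by the chiral ligand, which has to tell the hydrogen from the bulky di-ortho-substituted ring A aryl group on the trigonal carbon; the (S) configuration is the one required.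

Step 9
Reactants: 14 4-{(1S)-1-[3-(benzyloxy)-6-(2-ethyl-1,3-dioxolan-2-yl)-2,4-dimethoxyphenyl]-3-(trimethylsilyl)prop-2-yn-1-yl}-2,6-dimethoxyphenol
Product: 16 2-{4-(benzyloxy)-2-[(1S)-1-[4-(benzyloxy)-3,5-dimethoxyphenyl]prop-2-yn-1-yl]-3,5-dimethoxyphenyl}-2-ethyl-1,3-dioxolane, via silylalkyne benzyl ether 15 (not isolated)
Conditions: BnBr, K2CO3, DMF, rt; then MeOH, rt
Reagents that add atoms: benzyl bromide, BrCc1ccccc1
Why: Williamson etherification of the ring C phenol, then carbonate/methanol protodesilylation of the alkynylsilane in the same flask; the weak base should leave the doubly benzylic propargylic C1–H untouched.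

Step 10
Reactants: 16 2-{4-(benzyloxy)-2-[(1S)-1-[4-(benzyloxy)-3,5-dimethoxyphenyl]prop-2-yn-1-yl]-3,5-dimethoxyphenyl}-2-ethyl-1,3-dioxolane
Product: 17 1-{4-(benzyloxy)-2-[(1S)-1-[4-(benzyloxy)-3,5-dimethoxyphenyl]prop-2-yn-1-yl]-3,5-dimethoxyphenyl}propan-1-one
Conditions: 1 M HCl, THF, rt
Reagents that add atoms: water, O
Why: Acid-catalysed hydrolysis of the dioxolane, helped by the p-alkoxy-stabilised oxocarbenium ion; benzyl ethers, the terminal alkyne and C1 are inert to dilute aqueous acid.

Step 11
Reactants: 17 1-{4-(benzyloxy)-2-[(1S)-1-[4-(benzyloxy)-3,5-dimethoxyphenyl]prop-2-yn-1-yl]-3,5-dimethoxyphenyl}propan-1-one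
Product: 18 tert-butyl{[(1Z)-1-{4-(benzyloxy)-2-[(1S)-1-[4-(benzyloxy)-3,5-dimethoxyphenyl]prop-2-yn-1-yl]-3,5-dimethoxyphenyl}prop-1-en-1-yl]oxy}dimethylsilane
Conditions: TBSOTf, Et3N, CH2Cl2, 0 °C to rt
Reagents that add atoms: tert-butyldimethylsilyl trifluoromethanesulfonate, CC(C)(C)[Si](C)(C)OS(=O)(=O)C(F)(F)F
Why: Soft enolisation (silyl triflate activation of the carbonyl, deprotonation by the amine) should give mainly the (Z)-enol ether without a strong base, so neither the alkyne C–H nor the acidic C1–H is removed and C1 keeps its configuration. The enol geometry does not matter because the α-centre is erased in step 16.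

Step 12
Reactants: 18 tert-butyl{[(1Z)-1-{4-(benzyloxy)-2-[(1S)-1-[4-(benzyloxy)-3,5-dimethoxyphenyl]prop-2-yn-1-yl]-3,5-dimethoxyphenyl}prop-1-en-1-yl]oxy}dimethylsilane
Product: 19 (4S)-6-(benzyloxy)-4-[4-(benzyloxy)-3,5-dimethoxyphenyl]-5,7-dimethoxy-2-methyl-3-methylidene-3,4-dihydronaphthalen-1(2H)-one (both epimers at the methyl-bearing carbon)
Conditions: (Ph3P)AuNTf2 (5 mol%), CH2Cl2/MeOH 10:1, 0 °C to rt
Reagents that add atoms: none
Why: Cationic monovalent gold from (Ph3P)AuNTf2 binds the terminal alkyne of 18 and makes it electrophilic; the enol ether carbon C3 attacks the internal alkyne carbon C2 anti to gold, giving an exocyclic vinylgold species and a silyloxocarbenium ion at C4. Methanol removes the silyl group as its methyl ether and protodeauration releases the C2 methylene and the catalyst. The closest known reaction type is the gold-catalysed Conia-ene-type carbocyclisation of silyl enol ethers onto unactivated alkynes, established for 5-exo and 6-exo-dig closures. Ring B closes in the 6-exo-dig mode (ring atoms C1, C2, C3, C4, C4a, C8a, with the former alkyne terminus left outside as the methylene carbon). No stereocentre of the target is created: C3 forms as an epimer mixture that is erased in step 16, and the propargylic C1 centre takes part in no bond change under these non-basic conditions. The selectivity needed is 6-exo over 7-endo closure and C- over O-attack; the terminal alkyne directs the nucleophile to its substituted carbon, the ortho-disposed tether favours the benzo-fused six-membered ring, and the silyl group blocks the carbonyl oxygen. The reaction is to be stopped at full conversion and 19 hydrogenated without storage, because migration of the methylene into conjugation would lead on to a naphthol and destroy C1.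

Step 13
Reactants: 19 (4S)-6-(benzyloxy)-4-[4-(benzyloxy)-3,5-dimethoxyphenyl]-5,7-dimethoxy-2-methyl-3-methylidene-3,4-dihydronaphthalen-1(2H)-one
Product: 20 (3S,4S)-6-(benzyloxy)-4-[4-(benzyloxy)-3,5-dimethoxyphenyl]-5,7-dimethoxy-2,3-dimethyl-3,4-dihydronaphthalen-1(2H)-one (both epimers at the carbon next to the carbonyl)
Conditions: [Ir(cod)(PCy3)(py)]PF6 (5 mol%), H2 (1 atm), CH2Cl2, 0 °C to rt
Reagents that add atoms: none
Why: Homogeneous iridium-catalysed hydrogenation of the 1,1-disubstituted alkene, which leaves benzyl ethers and the aryl ketone alone. The C1 aryl group is held pseudoaxial by the C8 methoxy group and by allylic 1,3-strain with the methylene, so H2 should be delivered to the opposite face; the new C2 methyl group then lies cis to the aryl group, which is the (S) configuration at C2.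

Step 14
Reactants: 20 (3S,4S)-6-(benzyloxy)-4-[4-(benzyloxy)-3,5-dimethoxyphenyl]-5,7-dimethoxy-2,3-dimethyl-3,4-dihydronaphthalen-1(2H)-one
Product: 21 (3S,4S)-6-hydroxy-4-(4-hydroxy-3,5-dimethoxyphenyl)-5,7-dimethoxy-2,3-dimethyl-3,4-dihydronaphthalen-1(2H)-one (both epimers at the carbon next to the carbonyl)
Conditions: H2 (1 atm), 10% Pd/C, EtOAc, rt
Reagents that add atoms: none
Why: Heterogeneous hydrogenolysis of both aryl benzyl ethers, placed here because no alkene is present and neither C1 nor C2 is enolisable. In ethyl acetate at 1 atm the electron-rich aryl ketone should be reduced far more slowly than the benzylic C–O bonds are cleaved.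

Step 15
Reactants: 21 (3S,4S)-6-hydroxy-4-(4-hydroxy-3,5-dimethoxyphenyl)-5,7-dimethoxy-2,3-dimethyl-3,4-dihydronaphthalen-1(2H)-one
Product: 22 (3S,4S)-4-(4-hydroxy-3,5-dimethoxyphenyl)-5,7-dimethoxy-2,3-dimethyl-1,2,3,4-tetrahydronaphthalene-1,6-diol (mixture at the carbinol and the adjacent carbon)
Conditions: NaBH4 (excess), MeOH/THF, 0 °C; NH4Cl work-up
Reagents that add atoms: none
Why: Borohydride reduction of the aryl ketone to the C4 carbinol; the configurations at C4 and C3 do not matter because both carbons become trigonal in step 16. The low temperature keeps the p-hydroxybenzylic alcohol from ionising in the basic medium.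

Step 16
Reactants: 22 (3S,4S)-4-(4-hydroxy-3,5-dimethoxyphenyl)-5,7-dimethoxy-2,3-dimethyl-1,2,3,4-tetrahydronaphthalene-1,6-diol
Product: 23 (7S,8S)-8-(4-hydroxy-3,5-dimethoxyphenyl)-1,3-dimethoxy-6,7-dimethyl-7,8-dihydronaphthalen-2-ol (the target; C1 and C2 of the core both S)
Conditions: PPTS (10 mol%), 1,2-dichloroethane (dilute), 40 °C
Reagents that add atoms: none
Why: Acid-catalysed E1 dehydration: the C7 hydroxyl para to C4a lets C4 ionise to a quinone methide/benzylic cation under very mild acid, and the only proton whose loss re-aromatises ring A is the one on C3, which gives the C3=C4 alkene. C1 and C2 are outside the cationic system and should keep their configuration.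

## Compound list

1 | syringaldehyde (4-hydroxy-3,5-dimethoxybenzaldehyde) | COc1cc(C=O)cc(OC)c1O | starting material
2 | 4-(benzyloxy)-3,5-dimethoxybenzaldehyde | COc1cc(C=O)cc(OC)c1OCc1ccccc1 | intermediate
3 | 4-(benzyloxy)-2-bromo-3,5-dimethoxybenzaldehyde | COc1cc(C=O)c(Br)c(OC)c1OCc1ccccc1 | intermediate
4 | ethylmagnesium bromide | CC[Mg]Br | starting material
5 | rac-1-[4-(benzyloxy)-2-bromo-3,5-dimethoxyphenyl]propan-1-ol | CCC(O)c1cc(OC)c(OCc2ccccc2)c(OC)c1Br | intermediate
6 | 1-[4-(benzyloxy)-2-bromo-3,5-dimethoxyphenyl]propan-1-one | CCC(=O)c1cc(OC)c(OCc2ccccc2)c(OC)c1Br | intermediate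
7 | 2-[4-(benzyloxy)-2-bromo-3,5-dimethoxyphenyl]-2-ethyl-1,3-dioxolane | CCC1(OCCO1)c1cc(OC)c(OCc2ccccc2)c(OC)c1Br | intermediate
8 | 4-[(tert-butyldimethylsilyl)oxy]-3,5-dimethoxybenzaldehyde | COc1cc(C=O)cc(OC)c1O[Si](C)(C)C(C)(C)C | intermediate
9 | [3-(benzyloxy)-6-(2-ethyl-1,3-dioxolan-2-yl)-2,4-dimethoxyphenyl]lithium | CCC1(OCCO1)c1cc(OC)c(OCc2ccccc2)c(OC)c1[Li] | intermediate
10 | lithium alkoxide of the racemic diaryl carbinol (ring A aryl as in 9, ring C aryl as in 8) | CCC1(OCCO1)c1cc(OC)c(OCc2ccccc2)c(OC)c1C(O[Li])c1cc(OC)c(O[Si](C)(C)C(C)(C)C)c(OC)c1 | intermediate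
11 | rac-[3-(benzyloxy)-6-(2-ethyl-1,3-dioxolan-2-yl)-2,4-dimethoxyphenyl]{4-[(tert-butyldimethylsilyl)oxy]-3,5-dimethoxyphenyl}methyl acetate | CCC1(OCCO1)c1cc(OC)c(OCc2ccccc2)c(OC)c1C(OC(C)=O)c1cc(OC)c(O[Si](C)(C)C(C)(C)C)c(OC)c1 | intermediate
12 | trimethylsilylacetylene (ethynyltrimethylsilane) | C#C[Si](C)(C)C | starting material
13 | 4-{[3-(benzyloxy)-6-(2-ethyl-1,3-dioxolan-2-yl)-2,4-dimethoxyphenyl]methylidene}-2,6-dimethoxycyclohexa-2,5-dien-1-one | CCC1(OCCO1)c1cc(OC)c(OCc2ccccc2)c(OC)c1C=C1C=C(OC)C(=O)C(OC)=C1 | intermediate
14 | 4-{(1S)-1-[3-(benzyloxy)-6-(2-ethyl-1,3-dioxolan-2-yl)-2,4-dimethoxyphenyl]-3-(trimethylsilyl)prop-2-yn-1-yl}-2,6-dimethoxyphenol | C[Si](C)(C)C#C[C@@H](c1cc(OC)c(O)c(OC)c1)c1c(OC)c(OCc2ccccc2)c(OC)cc1C1(CC)OCCO1 | intermediate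
15 | 2-{4-(benzyloxy)-2-[(1S)-1-[4-(benzyloxy)-3,5-dimethoxyphenyl]-3-(trimethylsilyl)prop-2-yn-1-yl]-3,5-dimethoxyphenyl}-2-ethyl-1,3-dioxolane | C[Si](C)(C)C#C[C@@H](c1cc(OC)c(OCc2ccccc2)c(OC)c1)c1c(OC)c(OCc2ccccc2)c(OC)cc1C1(CC)OCCO1 | intermediate
16 | 2-{4-(benzyloxy)-2-[(1S)-1-[4-(benzyloxy)-3,5-dimethoxyphenyl]prop-2-yn-1-yl]-3,5-dimethoxyphenyl}-2-ethyl-1,3-dioxolane | C#C[C@@H](c1cc(OC)c(OCc2ccccc2)c(OC)c1)c1c(OC)c(OCc2ccccc2)c(OC)cc1C1(CC)OCCO1 | intermediate
17 | 1-{4-(benzyloxy)-2-[(1S)-1-[4-(benzyloxy)-3,5-dimethoxyphenyl]prop-2-yn-1-yl]-3,5-dimethoxyphenyl}propan-1-one | C#C[C@@H](c1cc(OC)c(OCc2ccccc2)c(OC)c1)c1c(OC)c(OCc2ccccc2)c(OC)cc1C(=O)CC | intermediate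
18 | tert-butyl{[(1Z)-1-{4-(benzyloxy)-2-[(1S)-1-[4-(benzyloxy)-3,5-dimethoxyphenyl]prop-2-yn-1-yl]-3,5-dimethoxyphenyl}prop-1-en-1-yl]oxy}dimethylsilane | C#C[C@@H](c1cc(OC)c(OCc2ccccc2)c(OC)c1)c1c(OC)c(OCc2ccccc2)c(OC)cc1/C(O[Si](C)(C)C(C)(C)C)=C/C | intermediate
19 | (4S)-6-(benzyloxy)-4-[4-(benzyloxy)-3,5-dimethoxyphenyl]-5,7-dimethoxy-2-methyl-3-methylidene-3,4-dihydronaphthalen-1(2H)-one, both epimers at the methyl-bearing carbon | COc1cc([C@H]2c3c(cc(OC)c(OCc4ccccc4)c3OC)C(=O)C(C)C2=C)cc(OC)c1OCc1ccccc1 | intermediate
20 | (3S,4S)-6-(benzyloxy)-4-[4-(benzyloxy)-3,5-dimethoxyphenyl]-5,7-dimethoxy-2,3-dimethyl-3,4-dihydronaphthalen-1(2H)-one, both epimers at the carbon next to the carbonyl | COc1cc([C@H]2c3c(cc(OC)c(OCc4ccccc4)c3OC)C(=O)C(C)[C@H]2C)cc(OC)c1OCc1ccccc1 | intermediate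
21 | (3S,4S)-6-hydroxy-4-(4-hydroxy-3,5-dimethoxyphenyl)-5,7-dimethoxy-2,3-dimethyl-3,4-dihydronaphthalen-1(2H)-one, both epimers at the carbon next to the carbonyl | COc1cc([C@H]2c3c(cc(OC)c(O)c3OC)C(=O)C(C)[C@H]2C)cc(OC)c1O | intermediate
22 | (3S,4S)-4-(4-hydroxy-3,5-dimethoxyphenyl)-5,7-dimethoxy-2,3-dimethyl-1,2,3,4-tetrahydronaphthalene-1,6-diol, mixture at the carbinol and the adjacent carbon | COc1cc([C@H]2c3c(cc(OC)c(O)c3OC)C(O)C(C)[C@H]2C)cc(OC)c1O | intermediate
23 | (7S,8S)-8-(4-hydroxy-3,5-dimethoxyphenyl)-1,3-dimethoxy-6,7-dimethyl-7,8-dihydronaphthalen-2-ol | COc1cc([C@H]2c3c(cc(OC)c(O)c3OC)C=C(C)[C@H]2C)cc(OC)c1O | target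

## Step count and least certain steps

Total: 16 steps. Longest linear sequence: 15 steps (steps 1–5 and 7–16; step 6 is the one-step side branch).

**Step 8 (labelled as a proposed method).** The most likely failure is insufficient enantioface discrimination or slow catalytic turnover at the hindered trigonal carbon of 13, which would leave time for oligomerisation of 13 or for an unselective background addition. The fallback uses known chemistry and sets out from 11 and comes back at 14. 13 is generated from 11 with TBAF as above and treated at −78 °C with commercial lithium (trimethylsilyl)acetylide in THF, a plain 1,6-addition of an organolithium reagent to a quinone methide. This gives racemic 4-{1-[3-(benzyloxy)-6-(2-ethyl-1,3-dioxolan-2-yl)-2,4-dimethoxyphenyl]-3-(trimethylsilyl)prop-2-yn-1-yl}-2,6-dimethoxyphenol F1. The enantiomers of F1 are separated by preparative chromatography on a chiral stationary phase, and the (S) enantiomer, which is 14, enters step 9.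

**Step 12 (key step).** Two processes threaten it. One is loss of the silyl group before ring closure, which returns 17. The other is migration of the exocyclic double bond of 19 into conjugation with the ketone, followed by enolisation to a naphthol, which would erase C1. The fallback changes the mode of bond formation from π-acid catalysis to a radical closure; it sets out from 18 and comes back at 19. 18 is brominated with N-bromosuccinimide in THF at −78 °C to 2-bromo-1-{4-(benzyloxy)-2-[(1S)-1-[4-(benzyloxy)-3,5-dimethoxyphenyl]prop-2-yn-1-yl]-3,5-dimethoxyphenyl}propan-1-one F2. F2 is cyclised with Bu3SnH and AIBN in benzene at 80 °C under slow addition: the α-keto radical at C3 adds 6-exo-dig to the alkyne and the vinyl radical takes up hydrogen, which should give 19 under neutral conditions.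

**Step 13.** The risk is poor facial selectivity if the epimerisable C3 methyl group comes to lie on the face opposite the aryl group, or iridium hydride-mediated migration of the alkene into conjugation. The fallback replaces concerted delivery of H2 on a metal by stepwise hydrogen-atom transfer; it sets out from 19 and comes back at 20 without a new compound. Mn(dpm)3 (cat.), PhSiH3 and tert-butyl hydroperoxide in isopropanol at room temperature would put a hydrogen atom on the methylene carbon. The tertiary C2 radical would then be quenched from the open face opposite the pseudoaxial aryl group, and no metal alkyl capable of β-hydride elimination is involved.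

**Step 14.** The risk is over-reduction of the aryl ketone on palladium, or incomplete cleavage of the two flanked benzyl ethers. The fallback replaces hydrogenolysis by Lewis acid cleavage; it sets out from 20 and comes back at 21 without a new compound. BCl3 with pentamethylbenzene as cation scavenger in CH2Cl2 at −78 °C is used, a substrate on which this reagent pair is safe because no alkene is present yet.

**Step 16.** The risk is intermolecular capture of the quinone methide/benzylic cation by a phenol or an electron-rich ring (oligomerisation), or acid-mediated drift of the double bond towards C1=C2. The fallback keeps the phenols protected through the dehydration; it sets out from 20 and comes back at 23.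
- 20 is reduced with NaBH4 in MeOH/THF to (3S,4S)-6-(benzyloxy)-4-[4-(benzyloxy)-3,5-dimethoxyphenyl]-5,7-dimethoxy-2,3-dimethyl-1,2,3,4-tetrahydronaphthalen-1-ol F3.
- F3 is dehydrated with methyl N-(triethylammoniosulfonyl)carbamate (Burgess reagent) in toluene at 60 °C to the di-O-benzyl ether of 23, F4.
- F4 is debenzylated with BCl3 and pentamethylbenzene in CH2Cl2 at −78 °C, quenched cold with methanol, to give 23.

## Further compounds

F1 | step 8 | rac-4-{1-[3-(benzyloxy)-6-(2-ethyl-1,3-dioxolan-2-yl)-2,4-dimethoxyphenyl]-3-(trimethylsilyl)prop-2-yn-1-yl}-2,6-dimethoxyphenol | C[Si](C)(C)C#CC(c1cc(OC)c(O)c(OC)c1)c1c(OC)c(OCc2ccccc2)c(OC)cc1C1(CC)OCCO1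
F2 | step 12 | 2-bromo-1-{4-(benzyloxy)-2-[(1S)-1-[4-(benzyloxy)-3,5-dimethoxyphenyl]prop-2-yn-1-yl]-3,5-dimethoxyphenyl}propan-1-one, both epimers at the bromine-bearing carbon | C#C[C@@H](c1cc(OC)c(OCc2ccccc2)c(OC)c1)c1c(OC)c(OCc2ccccc2)c(OC)cc1C(=O)C(C)Br
F0 | step 13 | none | none
F0 | step 14 | none | none
F3 | step 16 | (3S,4S)-6-(benzyloxy)-4-[4-(benzyloxy)-3,5-dimethoxyphenyl]-5,7-dimethoxy-2,3-dimethyl-1,2,3,4-tetrahydronaphthalen-1-ol, mixture at the carbinol and the adjacent carbon | COc1cc([C@H]2c3c(cc(OC)c(OCc4ccccc4)c3OC)C(O)C(C)[C@H]2C)cc(OC)c1OCc1ccccc1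
F4 | step 16 | di-O-benzyl ether of 23 | COc1cc([C@H]2c3c(cc(OC)c(OCc4ccccc4)c3OC)C=C(C)[C@H]2C)cc(OC)c1OCc1ccccc1
A1 | alternative 1 | pinacol boronate of the 1,1-diaryl-2-borylpropane, ring A carrying its C4 carbon as a dimethyl acetal, both phenols benzylated | COc1cc([C@@H](c2c(C(OC)OC)cc(OC)c(OCc3ccccc3)c2OC)[C@H](C)B2OC(C)(C)C(C)(C)O2)cc(OC)c1OCc1ccccc1
A2 | alternative 1 | (E)-2-{2-[4-(benzyloxy)-6-(dimethoxymethyl)-3,5... ring A styrenyl}pinacolboronate: ring A aryl–CH=CH–B(pin) with ortho dimethyl acetal | COC(OC)c1cc(OC)c(OCc2ccccc2)c(OC)c1/C=C/B1OC(C)(C)C(C)(C)O1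
A3 | alternative 1 | 4-(benzyloxy)-3,5-dimethoxyphenyl trifluoromethanesulfonate | COc1cc(OS(=O)(=O)C(F)(F)F)cc(OC)c1OCc1ccccc1
A4 | alternative 2 | endo cycloadduct, 4-hydroxytetralin cis-fused to the menthyloxy lactone | COc1cc([C@H]2c3c(cc(OC)c(OCc4ccccc4)c3OC)[C@@H](O)[C@@H]3[C@H]2[C@@H](O[C@H]2C[C@@H](C)CC[C@@H]2C(C)C)OC3=O)cc(OC)c1OCc1ccccc1
A5 | alternative 2 | 4-(benzyloxy)-2-[4-(benzyloxy)-3,5-dimethoxybenzyl]-3,5-dimethoxybenzaldehyde | COc1cc(Cc2c(OC)c(OCc3ccccc3)c(OC)cc2C=O)cc(OC)c1OCc1ccccc1
A6 | alternative 2 | (5S)-5-{[(1S,2R,5S)-2-isopropyl-5-methylcyclohexyl]oxy}furan-2(5H)-one | O=C1C=C[C@@H](O[C@H]2C[C@@H](C)CC[C@@H]2C(C)C)O1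
A7 | alternative 3 | di-O-benzyl ether of the target | COc1cc([C@H]2c3c(cc(OC)c(OCc4ccccc4)c3OC)C=C(C)[C@H]2C)cc(OC)c1OCc1ccccc1
A8 | alternative 3 | hydrazone of {4-(benzyloxy)-3,5-dimethoxyphenyl}{3-(benzyloxy)-2,4-dimethoxy-6-[(1Z)-2-methylbut-1-en-1-yl]phenyl}methanone | CC/C(C)=C\c1cc(OC)c(OCc2ccccc2)c(OC)c1C(=NN)c1cc(OC)c(OCc2ccccc2)c(OC)c1
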